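**Retrosynthetic overview**

- Ring numbering: C1 (C=O), C2 (two prenyl groups), C3 (C=O), C4 (isobutyryl), C5 (enol C-OH), C6 (OH, prenyl, R). The carbocycle is cut at C6-C1 and C5-C4, and the C6 prenyl group is cut at its CH2-CH= bond. This gives three components.
- Enabling feature: C5-C6 with its OH is the carboxyl carbon and α-carbon of an α-hydroxy acid (acceptor beside donor). C1-C2-C3-C4 is the complement (acceptor C1, donor C4). Because C2 is quaternary and cannot enolise, C1-C4 plus the isobutyryl C=O can be stored as a neutral, non-acidic six-membered enol lactone (a 3,3-diprenylpyran-2,4-dione ring), which releases the donor C4 only after C1 has reacted.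
- Components: (R)-2-tert-butyl-5-methylidene-1,3-dioxolan-4-one (from (R)-lactic acid, self-regeneration of stereocentres); 2-methyl-1-propenylmagnesium bromide; 6-isopropyl-3,3-diprenylpyran-2,4-dione (from the diketene-acetone adduct, isobutyryl chloride and prenyl acetate).
- Order of ring formation: dioxolanone ring (temporary), pyranone ring (temporary), carbocycle last. Both temporary rings are consumed in the operation that closes the carbocycle.

Key step: step 7

Assumption: the β-triketone of the target is a set of enol tautomers; name, SMILES and the descriptor R refer to the tautomer drawn.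

**Step 1**
Reactants: 1 (R)-lactic acid; 2 pivalaldehyde
Product: 3 (2R,5R)-2-tert-butyl-5-methyl-1,3-dioxolan-4-one (cis)
Conditions: TsOH·H2O (cat.), H2SO4 (cat.), pentane, reflux, Dean-Stark; recrystallisation from pentane at -78 °C
Reagents that add atoms: none
Why: Acid-catalysed acetalisation of an α-hydroxy acid with azeotropic removal of water; the existing (R)-centre sets the new acetal centre cis to the methyl group under thermodynamic control, and crystallisation should remove the minor trans isomer.

**Step 2**
Reactants: 3 (2R,5R)-2-tert-butyl-5-methyl-1,3-dioxolan-4-one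
Product: 4 (2S,5S)-5-bromo-2-tert-butyl-5-methyl-1,3-dioxolan-4-one (Br trans to tert-butyl; the C2 descriptor changes only through CIP priorities)
Conditions: N-bromosuccinimide, AIBN (cat.), PhCF3, reflux
Reagents that add atoms: N-bromosuccinimide, O=C1CCC(=O)N1Br
Why: Wohl-Ziegler-type radical bromination: the captodatively stabilised tertiary radical at C5 forms selectively and takes up bromine anti to the tert-butyl group, this centre is erased in the next step, and the acetal centre is untouched.

**Step 3**
Reactants: 4 (2S,5S)-5-bromo-2-tert-butyl-5-methyl-1,3-dioxolan-4-one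
Product: 5 (R)-2-tert-butyl-5-methylidene-1,3-dioxolan-4-one
Conditions: Et3N, Et2O, 0 °C to rt; filtration; stored cold with a trace of BHT
Reagents that add atoms: none
Why: E2 dehydrobromination of a tertiary α-bromo lactone whose only β-hydrogens are those of the methyl group gives the exocyclic α-alkoxyacrylate, in which the (R)-acetal carbon alone stores the chirality.

**Step 4**
Reactants: 6 2,2,6-trimethyl-4H-1,3-dioxin-4-one; 7 isobutyryl chloride
Product: 9 2,2-dimethyl-6-(3-methyl-2-oxobutyl)-4H-1,3-dioxin-4-one, via lithium dienolate 8 (not isolated)
Conditions: 6 (2 equiv), LiN(SiMe3)2 (2 equiv), THF, -78 °C; then 7 (1 equiv), -78 to -20 °C; aq NH4Cl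
Reagents that add atoms: none
Why: γ-Selective Claisen-type C-acylation of the vinylogous ester enolate by an acid chloride, with the second equivalent of dienolate absorbing the acidic proton of the product; no stereocentre is formed.

**Step 5**
Reactants: 9 2,2-dimethyl-6-(3-methyl-2-oxobutyl)-4H-1,3-dioxin-4-one
Product: 11 4-hydroxy-6-isopropyl-2H-pyran-2-one, via acylketene 10 (not isolated)
Conditions: toluene, 110 °C
Reagents that add atoms: none
Why: Thermal retro-hetero-Diels-Alder loss of acetone gives the acylketene, which the enol oxygen of the δ-ketone captures to close the six-membered lactone; this is the standard dioxinone route to 4-hydroxy-2-pyrones.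

**Step 6**
Reactants: 11 4-hydroxy-6-isopropyl-2H-pyran-2-one; 12 prenyl acetate
Product: 14 6-isopropyl-3,3-bis(3-methylbut-2-enyl)-2H-pyran-2,4(3H)-dione, via monoprenyl pyrone 13 (not isolated)
Conditions: 12 (2.5 equiv), Pd(PPh3)4 (5 mol %), i-Pr2NEt (2.2 equiv), dry THF, 55 °C
Reagents that add atoms: none
Why: Double Tsuji-Trost allylic alkylation: zerovalent palladium ionises prenyl acetate, the acidic pyrone (a cyclic β-keto lactone enol) attacks the unhindered terminus of the π-prenyl complex through C3, O-prenyl ethers re-ionise under the conditions so that the C,C-dialkylated non-acidic product accumulates, and no stereocentre arises because both groups are the same.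

**Step 7**
Reactants: 5 (R)-2-tert-butyl-5-methylidene-1,3-dioxolan-4-one; 15 2-methyl-1-propenylmagnesium bromide; 14 6-isopropyl-3,3-bis(3-methylbut-2-enyl)-2H-pyran-2,4(3H)-dione
Product: 18 (6R)-5,6-dihydroxy-4-(2-methylpropanoyl)-2,2,6-tris(3-methylbut-2-en-1-yl)cyclohex-4-ene-1,3-dione (target), via bromomagnesium enolate 16 (not isolated), via ring-opened bromomagnesium diketonate 17 (not isolated)
Conditions: 15 (1.0 equiv), CuBr·SMe2 (10 mol %), THF, -78 °C; slow addition of 5 (1.05 equiv); then 14 (1.0 equiv) in THF, -78 °C, 2 h, then to 0 °C; cold 1 M HCl
Reagents that add atoms: none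
Why: Proposed new method: copper-catalysed 1,4-addition of 15 to the exocyclic methylene of 5 completes the prenyl chain and gives the planar enolate 16, which attacks the lactone carbonyl (C2) of 14; collapse of the adduct opens the pyranone at its acyl-oxygen bond and frees the β-diketonate 17, whose central carbon closes onto the dioxolanone carbonyl, after which the acetal falls apart to pivalaldehyde and the acidic triketone proton passes to the tertiary alkoxide, so the chain ends in a stable magnesium triketonate and needs no added base. The closest known reaction types are the three-component conjugate addition-enolate trapping of organocopper chemistry, the anti-selective trapping of 2-tert-butyl-dioxolanone enolates (self-regeneration of stereocentres), the opening of 3,3-dialkylpyran-2,4-diones at C2 by oxygen and nitrogen nucleophiles, and the Claisen-type cyclisation of 3,5,7-triketo esters to acylphloroglucinols; new is their union through a carbon nucleophile in one flask. The only ring closed is the carbocycle, by 6-exo-trig attack of the diketonate carbon (6-enolexo) on the ester carbonyl, a Dieckmann-type closure, while both temporary rings are opened. The single stereocentre C6 is set when 16 is acylated: the tert-butyl group on the (R)-acetal carbon shields one face, the acyl carbon enters anti to it, which corresponds to 6R, and the centre is then quaternary and cannot epimerise. The step needs three selectivities: 1,4- over 1,2-addition to 5 (secured by monovalent copper and the s-cis-locked unsubstituted methylene); attack of 16 on the lactone carbonyl of 14 rather than on C4=O or C6 (the enol-ester carbonyl is the most electrophilic site and can be chelated with C4=O by magnesium, C4=O is a deactivated vinylogous ester carbonyl, C6 is shielded by isopropyl, and the quaternary C3 leaves no acidic α-hydrogen to quench the enolate); and C- over O-acylation in the closure (O-acylation is reversible, whereas C-acylation is drained by triketonate formation and loss of pivalaldehyde).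

**Compound list**

1 | (R)-lactic acid | C[C@@H](O)C(=O)O | starting material
2 | pivalaldehyde | CC(C)(C)C=O | starting material
3 | (2R,5R)-2-tert-butyl-5-methyl-1,3-dioxolan-4-one | O=C1O[C@H](C(C)(C)C)O[C@@H]1C | intermediate
4 | (2S,5S)-5-bromo-2-tert-butyl-5-methyl-1,3-dioxolan-4-one | O=C1O[C@H](C(C)(C)C)O[C@@]1(C)Br | intermediate
5 | (R)-2-tert-butyl-5-methylidene-1,3-dioxolan-4-one | O=C1O[C@H](C(C)(C)C)OC1=C | intermediate
6 | 2,2,6-trimethyl-4H-1,3-dioxin-4-one | CC1=CC(=O)OC(C)(C)O1 | starting material
7 | isobutyryl chloride | CC(C)C(=O)Cl | starting material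
8 | lithium 2,2-dimethyl-6-methylidene-1,3-dioxin-4-olate (dienolate of 6) | [Li+].C=C1C=C([O-])OC(C)(C)O1 | intermediate
9 | 2,2-dimethyl-6-(3-methyl-2-oxobutyl)-4H-1,3-dioxin-4-one | CC(C)C(=O)CC1=CC(=O)OC(C)(C)O1 | intermediate
10 | 6-methyl-3,5-dioxohept-1-en-1-one (acylketene) | CC(C)C(=O)CC(=O)C=C=O | intermediate
11 | 4-hydroxy-6-isopropyl-2H-pyran-2-one | CC(C)C1=CC(O)=CC(=O)O1 | intermediate
12 | prenyl acetate (3-methylbut-2-enyl acetate) | CC(C)=CCOC(C)=O | starting material
13 | 4-hydroxy-6-isopropyl-3-(3-methylbut-2-enyl)-2H-pyran-2-one | CC(C)C1=CC(O)=C(CC=C(C)C)C(=O)O1 | intermediate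
14 | 6-isopropyl-3,3-bis(3-methylbut-2-enyl)-2H-pyran-2,4(3H)-dione | CC(C)C1=CC(=O)C(CC=C(C)C)(CC=C(C)C)C(=O)O1 | intermediate
15 | 2-methyl-1-propenylmagnesium bromide | CC(C)=C[Mg]Br | starting material
16 | bromomagnesium (2R)-2-tert-butyl-5-(3-methylbut-2-enyl)-1,3-dioxol-4-olate | Br[Mg]OC1=C(CC=C(C)C)O[C@@H](C(C)(C)C)O1 | intermediate
17 | bromomagnesium diketonate of (2R,5S)-2-tert-butyl-5-[6-methyl-2,2-bis(3-methylbut-2-enyl)-3,5-dioxoheptanoyl]-5-(3-methylbut-2-enyl)-1,3-dioxolan-4-one | O=C1O[C@H](C(C)(C)C)O[C@@]1(CC=C(C)C)C(=O)C(CC=C(C)C)(CC=C(C)C)C(=O)C=C(O[Mg]Br)C(C)C | intermediate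
18 | (6R)-5,6-dihydroxy-4-(2-methylpropanoyl)-2,2,6-tris(3-methylbut-2-en-1-yl)cyclohex-4-ene-1,3-dione | CC(C)=CCC1(CC=C(C)C)C(=O)C(C(=O)C(C)C)=C(O)[C@](O)(CC=C(C)C)C1=O | target

**Step count**

Total step count: 7. Longest linear sequence: 4 steps (steps 1, 2, 3, 7, or steps 4, 5, 6, 7).

**Steps most likely to fail**

1. Step 7 (Proposed new method).
   - What may go wrong: the hindered enolate may add too slowly to the neopentyl-type lactone carbonyl. Michael oligomerisation with unreacted acceptor, proton transfer from the isopropyl methine, or thermal fragmentation of the enolate could then take over. The closure may also stall at the diketonate stage.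
   - Fallback (known chemistry): it sets out from 7 and comes back at 18. Friedel-Crafts acylation of phloroglucinol with 7 (AlCl3, CH2Cl2/nitromethane) should give phlorisobutyrophenone F1. The classical dearomatising threefold C-prenylation of acylphloroglucinols (prenyl bromide, aq KOH, 0 °C) should give colupulone F2. Deprotonation with KN(SiMe3)2 in THF at -78 °C is followed by asymmetric enolate hydroxylation with an enantiopure (camphorylsulfonyl)oxaziridine at the prenyl-bearing ring carbon, the site at which this ring system accepts electrophilic oxygen. This leads to 18. The antipode of the reagent is chosen after a trial of the sense of induction, and the product is enriched by crystallisation of a salt with a chiral amine.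

2. Step 6.
   - What may go wrong: the second alkylation may stop at the monoprenyl stage, drift to O- or C5-alkylation, or take the branched terminus of the π-prenyl complex. The product lactone may also be opened by adventitious nucleophiles.
   - Fallback: it sets out from 12 and comes back at 14, and builds the quaternary carbon on a malonate, where C-alkylation is unambiguous.
     - Tsuji-Trost double prenylation of dimethyl malonate with 12 (NaH, Pd(PPh3)4, THF) should give dimethyl 2,2-bis(3-methylbut-2-enyl)malonate F3.
     - Saponification (KOH, aq EtOH, reflux) gives 2,2-bis(3-methylbut-2-enyl)malonic acid F4.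
     - Neutral chlorination with 1-chloro-N,N,2-trimethylpropenylamine gives 2,2-bis(3-methylbut-2-enyl)malonyl dichloride F5.
     - F5 is treated with 3-methyl-2-(trimethylsilyloxy)but-1-ene F6, made from 3-methylbutan-2-one with LiN(i-Pr)2 and Me3SiCl. In CH2Cl2 with 2,6-lutidine (-78 °C to rt) this should give C-acylation followed by O-acylation, the pyranone synthesis from malonyl dichlorides and enol silyl ethers, and so 14.

3. Step 4.
   - What may go wrong: O-acylation or double acylation of the dienolate, and proton exchange between product and dienolate, may erode the conversion.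
   - Fallback: it sets out from 7 and comes back at 11, bypassing steps 4 and 5. Reaction of 7 with N,O-dimethylhydroxylamine hydrochloride and pyridine gives N-methoxy-N,2-dimethylpropanamide F7. Acylation of the dianion of methyl acetoacetate (NaH, then n-BuLi, THF, 0 °C) at its terminal carbon with F7 gives methyl 6-methyl-3,5-dioxoheptanoate F8. Base-induced lactonisation (DBU, toluene, reflux) gives 11.

**Further compounds**

F1 | step 7 | phlorisobutyrophenone, 2-methyl-1-(2,4,6-trihydroxyphenyl)propan-1-one | CC(C)C(=O)c1c(O)cc(O)cc1O
F2 | step 7 | colupulone | CC(C)C(=O)C1=C(O)C(CC=C(C)C)=C(O)C(CC=C(C)C)(CC=C(C)C)C1=O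
F3 | step 6 | dimethyl 2,2-bis(3-methylbut-2-enyl)malonate | COC(=O)C(CC=C(C)C)(CC=C(C)C)C(=O)OC
F4 | step 6 | 2,2-bis(3-methylbut-2-enyl)malonic acid | OC(=O)C(CC=C(C)C)(CC=C(C)C)C(=O)O
F5 | step 6 | 2,2-bis(3-methylbut-2-enyl)malonyl dichloride | ClC(=O)C(CC=C(C)C)(CC=C(C)C)C(=O)Cl
F6 | step 6 | 3-methyl-2-(trimethylsilyloxy)but-1-ene | C=C(O[Si](C)(C)C)C(C)C
F7 | step 4 | N-methoxy-N,2-dimethylpropanamide | CC(C)C(=O)N(C)OC
F8 | step 4 | methyl 6-methyl-3,5-dioxoheptanoate | COC(=O)CC(=O)CC(=O)C(C)C
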